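Begin at late times and count backwards from the target a flask can hold at the end: each target contains one open intermediate, so target stays below what has opened.

common to all: substrate 0.20 M; partner 0.260 M; time 80 s
- green: at 70 °C until 25 s, from then on at 10 °C
- ochre: temperature 70 °C
- amber: temperature 40 °C
- grey: temperature 10 °C

- the best flask by amount of target, in percent of the substrate charged; "all alike" if 1.5 percentage points covers them all (green / ochre / amber / grey / all alike)
- amount of target at the end, in percent of the substrate charged, green
- amount of target at the end, in percent of the substrate charged, ochre
- amount of target at the end, in percent of the substrate charged, amber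
- amount of target at the end, in percent of the substrate charged, grey

- two of one species on the left: rate k times its square, two consumed each time
- constants are those at 70 °C; use the activation energies and enthalpies for any other temperature

    2 second intermediate → homo product (k1 = 0.23 /M/s, Ea1 = 61.0 kJ/mol)
    substrate → open intermediate (k2 = 0.094 /s, Ea2 = 89.0 kJ/mol)
    open intermediate + second intermediate → target (k3 = 1.9 /M/s, Ea3 = 43.0 kJ/mol)
    substrate ⇌ dormant form (K4 = 0.22, k4 = 0.031 /s, Ea4 = 88.0 kJ/mol, ΔH4 = 6.00 kJ/mol)
    partner → second intermediate (k5 = 0.34 /s, Ea5 = 83.0 kJ/mol)
    (constants at 70 °C)

First ask how much can have opened. Substrate opens at k·c(substrate), and substrate parked as dormant form does not open while parked, so take the first-order loss without parking as the upper bound and integrate it in closed form as one minus exp(−k·t). In ochre, with 0.094 /s over 80 s, this gives 99.9%, and this number, the share of the charged substrate that could have opened with none ever parked as dormant form, is the opening ceiling.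

Then ask what cooling does to it. With 89.0 kJ/mol, the opening constant falls to 0.00473 /s in amber and 1.27 × 10⁻⁴ /s in grey. So the ceiling on target in amber reads 31.5%, and in grey 1.01%. Green runs hot for 25 s and cold afterwards, so add its two exponents, which gives 90.5%.

Last, ask whether partner can keep pace in amber. The same closed form, with the constant of partner at 0.0209 /s, delivers 106% of the charged substrate, more than the opening ceiling of amber, so in amber the opening gives the tighter of these two ceilings. The ceilings put ochre first; my reckoning stops there, with bounds and an order rather than amounts.

The forecast, from “rough stepwise hand integration”, names ochre and gives amounts: 68.7% in green, 80% in ochre, 24% in amber and 0.03% in grey.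

The simulation names ochre, with 69.2% in green, 80.3% in ochre, 23.8% in amber and 0.0298% in grey, so the forecast stands within its tolerance.

Hold ochre against its ceiling of 99.9%: open intermediate waits at 19.3% with c(second intermediate), the limiting reagent, down at 4.90 × 10⁻⁴ M, and the step to homo product is the main reason, since the same ochre run without that step reaches 99.2%. Then take grey, left until 800 s: its constant of 1.27 × 10⁻⁴ /s now gives a ceiling of 9.63%, and target there stands at 7.53%.

The rate constants are invented; the rest is arithmetic.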